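**Plan**

- Ring numbering: C1 is the quinone carbonyl carbon between the methoxy carbon C2 and the chain carbon C6. C2–C3–C4–C5 carry the methoxy group (C2) and the other ring oxygen (C4) and correspond to a 1,1-dimethoxy-3-silyloxybutadiene. C6–C1 correspond to an alkyne whose acetyl group on C1 activates the cycloaddition and is later exchanged for the C1 oxygen.
- Retrosynthesis: quinone to hydroquinone; the C1–O bond back to a C1–acetyl bond (Dakin oxidation); ring bonds C5–C6 and C1–C2 cut by a [4+2] benzannulation; then the alkyne–acetyl bond and the alkyne–CH2 bond of the side chain.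
- Forward: the full chain is built first from ω-pentadecalactone (bromo acid, acetylide alkylation, esterification, acyl Sonogashira). The diene is made in two steps from ketene dimethyl acetal. The only ring closes in step 7 with the chain already attached, and two oxidation steps finish the synthesis.
- Stereochemistry: the target has no stereocentre and no stereogenic double bond. The only selectivity needed is the regiochemistry of the ring closure, set by the polarity of diene and ynone.

Key step: step 7

Remark: the acetyl ketone, twisted out of the ring plane by its two ortho substituents, is assumed to react as an ordinary ketone in alkaline H2O2, as hindered 2,6-disubstituted acetophenones do in Baeyer–Villiger oxidations.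

**Step 1**
Reactants: 1 ω-pentadecalactone (oxacyclohexadecan-2-one)
Product: 2 15-bromopentadecanoic acid
Conditions: 48% aq. HBr, conc. H2SO4, AcOH, reflux
Reagents that add atoms: hydrogen bromide, Br
Why: Acid-mediated lactone opening with SN2 displacement of the protonated primary oxygen by bromide (HBr cleavage of a primary alkyl C–O bond) should give the ω-bromo acid, since the chain carries no other reactive site.

**Step 2**
Reactants: 2 15-bromopentadecanoic acid
Product: 3 heptadec-16-ynoic acid
Conditions: LiC≡CH·H2NCH2CH2NH2 (3 equiv), DMSO, rt; then 1 M HCl
Reagents that add atoms: lithium acetylide–ethylenediamine complex, [Li]C#C.NCCN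
Why: SN2 alkylation of lithium acetylide by a primary bromide in DMSO is the standard route to ω-alkynoic acids, and the first equivalent of acetylide forms the lithium carboxylate, which resists further attack.

**Step 3**
Reactants: 3 heptadec-16-ynoic acid
Product: 4 methyl heptadec-16-ynoate
Conditions: MeOH, H2SO4 (cat.), reflux
Reagents that add atoms: methanol, CO
Why: Fischer esterification in excess methanol should mask the acid for the coupling and cycloaddition steps, a terminal alkyne being inert to catalytic acid.

**Step 4**
Reactants: 4 methyl heptadec-16-ynoate, 5 acetyl chloride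
Product: 6 methyl 18-oxononadec-16-ynoate
Conditions: PdCl2(PPh3)2 (2 mol %), CuI (4 mol %), Et3N (1.2 equiv), THF, rt
Reagents that add atoms: none
Why: Acyl Sonogashira coupling, in which the acid chloride adds oxidatively to zerovalent palladium formed in situ, the copper acetylide of 4 transmetalates and reductive elimination gives the conjugated ynone without touching the methyl ester.

**Step 5**
Reactants: 7 1,1-dimethoxyethene (ketene dimethyl acetal), 5 acetyl chloride
Product: 8 4,4-dimethoxybut-3-en-2-one
Conditions: Et3N (1.1 equiv), Et2O, 0 °C to rt
Reagents that add atoms: none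
Why: C-Acylation of the strongly nucleophilic ketene acetal at its CH2 carbon, followed by loss of HCl to the amine, is the established way to β-acyl ketene acetals.

**Step 6**
Reactants: 8 4,4-dimethoxybut-3-en-2-one
Product: 9 1,1-dimethoxy-3-(trimethylsilyloxy)buta-1,3-diene
Conditions: LiN(iPr)2 (1.1 equiv), THF, −78 °C; Me3SiCl, −78 °C to rt; non-aqueous work-up, distillation
Reagents that add atoms: chlorotrimethylsilane, C[Si](C)(C)Cl
Why: Kinetic deprotonation of the only enolisable position, the acetyl CH3, and O-silylation of the cross-conjugated enolate (silyl enol ether formation) should give the 2-silyloxydiene, which is used at once because it is moisture-sensitive.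

**Step 7**
Reactants: 6 methyl 18-oxononadec-16-ynoate, 9 1,1-dimethoxy-3-(trimethylsilyloxy)buta-1,3-diene
Product: 12 methyl 15-(2-acetyl-5-hydroxy-3-methoxyphenyl)pentadecanoate, via cyclohexadiene ketal adduct 10 (not isolated), via aryl trimethylsilyl ether 11 (not isolated)
Conditions: 9 (2.5 equiv), toluene, 110 °C, sealed tube; then 1 M HCl, THF, rt
Reagents that add atoms: none
Why: The electron-rich diene 9 and the electron-poor alkyne of 6 should combine in a thermal, normal-electron-demand [4+2] cycloaddition that is concerted but strongly asynchronous (in the limit a Michael addition followed by closure of the allenolate carbon on the dimethoxycarbenium carbon), the bond from the diene CH2 to the chain-bearing β-carbon (C5–C6) leading and the bond from the ketene-acetal carbon to the acetyl-bearing α-carbon (C1–C2) following. The closest known reaction type is the benzannulation of 1,1-dialkoxy-3-silyloxybutadienes with acetylenic ketones and esters, which gives 4-hydroxy-2-alkoxyaryl carbonyl compounds. The single six-membered carbocycle is closed by the cycloaddition itself, four ring atoms (C2–C5) coming from the diene and two (C6, C1) from the alkyne, both new sigma bonds forming between the two components. Adduct 10 carries a ketal at C2 and a CH2 at C5, so 1,4-elimination of methanol is driven by aromatisation and leaves the C2 methoxy group in place, and dilute acid then cleaves the aryl silyl ether 11 to the C4 phenol. No stereocentre is formed; the selectivity needed is regiochemical (hydroxyl para and methoxy ortho to the acetyl group), and it is secured by the matched polarisation of the partners, the largest HOMO coefficient lying on the diene CH2 and the largest LUMO coefficient on the ynone β-carbon. Working without a Lewis acid keeps the ketone carbonyl from reacting as a heterodienophile and leaves the methyl ester untouched.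

**Step 8**
Reactants: 12 methyl 15-(2-acetyl-5-hydroxy-3-methoxyphenyl)pentadecanoate
Product: 15 15-(2,5-dihydroxy-3-methoxyphenyl)pentadecanoic acid, via aryl acetate 13 (not isolated), via hydroquinone methyl ester 14 (not isolated)
Conditions: 30% aq. H2O2 (1.5 equiv), 2 M aq. NaOH (5 equiv), THF/MeOH, 0 °C to rt, argon; then 1 M HCl
Reagents that add atoms: hydrogen peroxide, OO; sodium hydroxide, [Na+].[OH-]
Why: Dakin oxidation, in which hydroperoxide anion adds to the aryl ketone, the electron-rich aryl group (pushed by the para phenoxide and the ortho methoxy group) migrates to oxygen to give aryl acetate 13, and the excess hydroxide then cleaves this acetate and the methyl ester, so that acidification under argon should deliver the hydroquinone acid.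

**Step 9**
Reactants: 15 15-(2,5-dihydroxy-3-methoxyphenyl)pentadecanoic acid
Product: 16 15-(5-methoxy-3,6-dioxocyclohexa-1,4-dien-1-yl)pentadecanoic acid
Conditions: FeCl3 (2.5 equiv), MeCN/H2O, rt
Reagents that add atoms: none
Why: Two successive one-electron oxidations of the electron-rich hydroquinone by FeCl3 (the classical hydroquinone-to-quinone oxidation) should give the p-benzoquinone, the acidic medium leaving the methoxy group and the carboxylic acid untouched.

**Compound list**

1 | ω-pentadecalactone (oxacyclohexadecan-2-one) | O=C1CCCCCCCCCCCCCCO1 | starting material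
2 | 15-bromopentadecanoic acid | OC(=O)CCCCCCCCCCCCCCBr | intermediate
3 | heptadec-16-ynoic acid | OC(=O)CCCCCCCCCCCCCCC#C | intermediate
4 | methyl heptadec-16-ynoate | COC(=O)CCCCCCCCCCCCCCC#C | intermediate
5 | acetyl chloride | CC(Cl)=O | starting material
6 | methyl 18-oxononadec-16-ynoate | COC(=O)CCCCCCCCCCCCCCC#CC(C)=O | intermediate
7 | 1,1-dimethoxyethene (ketene dimethyl acetal) | C=C(OC)OC | starting material
8 | 4,4-dimethoxybut-3-en-2-one | CC(=O)C=C(OC)OC | intermediate
9 | 1,1-dimethoxy-3-(trimethylsilyloxy)buta-1,3-diene | COC(OC)=CC(=C)O[Si](C)(C)C | intermediate
10 | methyl 15-[2-acetyl-3,3-dimethoxy-5-(trimethylsilyloxy)cyclohexa-1,4-dien-1-yl]pentadecanoate (not isolated) | COC(=O)CCCCCCCCCCCCCCC1=C(C(C)=O)C(OC)(OC)C=C(O[Si](C)(C)C)C1 | intermediate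
11 | methyl 15-[2-acetyl-3-methoxy-5-(trimethylsilyloxy)phenyl]pentadecanoate (not isolated) | COC(=O)CCCCCCCCCCCCCCc1cc(O[Si](C)(C)C)cc(OC)c1C(C)=O | intermediate
12 | methyl 15-(2-acetyl-5-hydroxy-3-methoxyphenyl)pentadecanoate | COC(=O)CCCCCCCCCCCCCCc1cc(O)cc(OC)c1C(C)=O | intermediate
13 | methyl 15-(2-acetoxy-5-hydroxy-3-methoxyphenyl)pentadecanoate (not isolated) | COC(=O)CCCCCCCCCCCCCCc1cc(O)cc(OC)c1OC(C)=O | intermediate
14 | methyl 15-(2,5-dihydroxy-3-methoxyphenyl)pentadecanoate (not isolated) | COC(=O)CCCCCCCCCCCCCCc1cc(O)cc(OC)c1O | intermediate
15 | 15-(2,5-dihydroxy-3-methoxyphenyl)pentadecanoic acid | OC(=O)CCCCCCCCCCCCCCc1cc(O)cc(OC)c1O | intermediate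
16 | 15-(5-methoxy-3,6-dioxocyclohexa-1,4-dien-1-yl)pentadecanoic acid | COC1=CC(=O)C=C(CCCCCCCCCCCCCCC(=O)O)C1=O | target

**Step count**

Total: 9 steps. Longest linear sequence: 7 steps (steps 1, 2, 3, 4, 7, 8, 9 from ω-pentadecalactone); the diene branch (steps 5 and 6) joins at step 7.

**Steps most likely to fail**

Step 7. The cycloaddition may be too slow for a β-alkyl-substituted ynone, so that thermal decomposition or protodesilylation of the diene, or arrest at an open-chain Michael adduct, competes with ring closure. The fallback builds the arene without a cycloaddition and sets out from 2. After conversion of 2 into its chloromagnesium carboxylate with MeMgCl, coupling with 3,5-dimethoxyphenylmagnesium bromide under Li2CuCl4 catalysis in THF should give 15-(3,5-dimethoxyphenyl)pentadecanoic acid F1. Mono-demethylation with NaSEt in DMF at 140 °C, which stops after one ether because the phenoxide deactivates the ring, should give 15-(3-hydroxy-5-methoxyphenyl)pentadecanoic acid F2. Teuber oxidation with (KSO3)2NO in KH2PO4-buffered aqueous acetone should then place the new oxygen para to the phenol, between methoxy group and chain, and return to the route at 16.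

Step 8. Hydroperoxide addition to the ketone flanked by two ortho substituents may be slow, and the electron-rich hydroquinone may be over-oxidised in alkaline peroxide to the quinone and then degraded. The fallback avoids a free hydroquinone in base and sets out from 12. O-Methylation (MeI, K2CO3, acetone) should give methyl 15-(2-acetyl-3,5-dimethoxyphenyl)pentadecanoate F3. Baeyer–Villiger oxidation with mCPBA in NaHCO3-buffered CH2Cl2, with migration of the electron-rich aryl group, should give methyl 15-(2-acetoxy-3,5-dimethoxyphenyl)pentadecanoate F4. LiOH in aqueous THF under argon should cleave the acetate and the methyl ester to 15-(2-hydroxy-3,5-dimethoxyphenyl)pentadecanoic acid F5. Oxidative demethylation of this para-methoxyphenol with (NH4)2Ce(NO3)6 in aqueous MeCN should return to the route at 16.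

Step 4. Dehydrochlorination of acetyl chloride to ketene by Et3N and copper-mediated homocoupling of the alkyne may outrun acyl transfer to palladium. The fallback replaces the catalytic coupling by a Weinreb amide acylation and sets out from 3. Double deprotonation with n-BuLi (2.1 equiv) in THF/DMPU at −78 °C and addition of N-methoxy-N-methylacetamide, which reacts only at the acetylide carbon, should give 18-oxononadec-16-ynoic acid F6. Carboxylate alkylation with MeI and KHCO3 in DMF at rt then returns to the route at 6.

**Further compounds**

F1 | step 7 | 15-(3,5-dimethoxyphenyl)pentadecanoic acid | OC(=O)CCCCCCCCCCCCCCc1cc(OC)cc(OC)c1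
F2 | step 7 | 15-(3-hydroxy-5-methoxyphenyl)pentadecanoic acid | OC(=O)CCCCCCCCCCCCCCc1cc(O)cc(OC)c1
F3 | step 8 | methyl 15-(2-acetyl-3,5-dimethoxyphenyl)pentadecanoate | COC(=O)CCCCCCCCCCCCCCc1cc(OC)cc(OC)c1C(C)=O
F4 | step 8 | methyl 15-(2-acetoxy-3,5-dimethoxyphenyl)pentadecanoate | COC(=O)CCCCCCCCCCCCCCc1cc(OC)cc(OC)c1OC(C)=O
F5 | step 8 | 15-(2-hydroxy-3,5-dimethoxyphenyl)pentadecanoic acid | OC(=O)CCCCCCCCCCCCCCc1cc(OC)cc(OC)c1O
F6 | step 4 | 18-oxononadec-16-ynoic acid | OC(=O)CCCCCCCCCCCCCCC#CC(C)=O
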